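Electrophile left is the amount that counts: whatever has gone from it is reacted, so each answer is the charge minus what stands at 20 min.

| setting | birch | larch | red | grey | green |
|---|---|---|---|---|---|
| electrophile | 0.10 M | 0.10 M | 0.10 M | 0.10 M | 0.10 M |
| nucleophile | 0.19 M | 0.82 M | 0.300 M | 0.600 M | 0.150 M |
| remark | run made earlier | run made earlier |  |  |  |
| time |  |  | 20 min | 20 min | 20 min |

- birch (time / min: electrophile / %, target / %): 4.00: 57.9, 34.5; 8.00: 44.6, 40.7; 12.0: 37.0, 45.1; 15.0: 32.0, 46.4; 20.0: 26.5, 49.2
- larch (time / min: electrophile / %, target / %): 1.50: 47.4, 50.1; 3.00: 34.1, 61.1; 6.00: 24.6, 68.8; 10.0: 17.0, 73.6; 20.0: 10.1, 77.4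

(readings scatter by 0.5 percentage points)

- what has gone from electrophile into another species counts as reacted, even if it can come back

- part of the electrophile that has reacted at the end, red
- part of the electrophile that has reacted at the end, grey
- part of the electrophile that has reacted at the end, green
- what raising the concentration of nucleophile from its lowest to its highest value here does to the part of the electrophile that has reacted (changes below 5 percentage points count as none) (no change / it falls / it rises)

Half-lives spent means the number of halvings that lead from the charge to the amount left; no constant half-life is assumed. At 20.0 min, birch has spent 1.92 and larch 3.31.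

My first way draws a straight line through these counts against ln[nucleophile], with slope 0.952. Red gets 2.35 and grey 3.01. Green's half-lives spent are 1.69. Reacted is then 80.4%, 87.6% and 69.0%. That is a rise of 19 percentage points, above the margin.

My second way uses the dose, [nucleophile] × time, and borrows the run moment of equal dose. Red matches larch at 7.32 min, which gives 78.2% reacted. Green matches birch at 15.8 min, which gives 68.9%. Green's two figures lie close, but that is no check: both rest on birch's electrophile reading of 26.5% at 20.0 min.

Red parts, and the second way cheats. Its larch moment is younger than red's 20 min, and its birch moment is younger than green's 20 min. Larch's gap below the full balance also grows from 6.6 points at 6.00 min to 12 points at 20.0 min. Minutes therefore count apart from the dose, so the second way reads too little reacted. I commit to the first way.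

The forecast, “So I interpolate empirically”, gives 80.2% (77.5% to 83%) for red, 87.5% (85.5% to 89.5%) for grey and 68.5% (65% to 71.5%) for green. Its trend: it rises. Its green stands 0.50 points below my first way.

The flasks give 79.8% for red, 87.5% for grey and 70.1% for green. The trend: it rises, by 17 points.

    electrophile + nucleophile → acid set free + target (k = 1.20 /M/min)
    nucleophile + acid set free ⇌ protonated nucleophile, settled at all times (K = 6600 /M)
    electrophile ⇌ dormant form (K = 18.0, k = 0.0290 /min)
    2 nucleophile → self-condensation product (k = 0.980 /M/min)

Green holds 30% of its electrophile at the end, a count of 1.74 half-lives against the 1.69 reckoned. The neighbour flask is green with 0.25 M of electrophile. Nucleophile and time are held, so the dose is green's, and the carried count of 1.69 gives 31.0% left. That flask holds 41.5% electrophile, which is 1.27 half-lives spent and 58.5% reacted. Its target stands at 25.0%. Nucleophile is its limiting reagent, with 0.82% of its own charge left unbound.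

The earlier runs and the new flask were computed from invented constants, and the scatter is random.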